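**Plan**
1. Rings: cap A (3,5-dihydroxyphenoxy) sits on the oxygen at C2 of hub B. From the oxygens at C1 and C3 of B, two identical arms run through ring C and ring D to the C-linked phloroglucinol ring E (C and D are numbered from the carbon bearing the inner ether oxygen, E from the biaryl carbon).
2. Cuts: first the 17 O–CH3 bonds of a methylated octamer, then both ring D C5–ring E C1 biaryl bonds together. After that come the two B–O–C ethers, the C–O–D ether of each arm and the A–O–B ether.
3. Enabling feature: unarylated ring D has its only free OH at C4. Its para carbon C1 is blocked by the ether oxygen to ring C and shielded by OMe at C2 and C6. Its ortho CH carbons C3 and C5 are mirror-related, so oxidation at that OH can forge only the C5–C1(E) bond of the target.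
4. The ring D 4-OH travels as the formyl group of syringaldehyde and is unveiled by Baeyer–Villiger oxidation, so in every ether coupling only the reacting phenol is free.
5. Forward order: A onto B, D onto C, two C–D arms onto A–B, CHO to OH on both arms, two rings E onto both rings D, then global demethylation. All eight rings are bought as benzenes and none is constructed.
6. Stereochemistry: there is no stereocentre, and the two tetra-ortho-substituted axes are not stereogenic because ring E bears identical groups at C2 and C6.

Key step: step 7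

Remark: compounds 1, 2, 4, 6 and 13 are taken to be catalogue chemicals. The methyl ether is the spectator group on every oxygen that is not reacting.

Step 1
Reactants: 1 2,6-dibromo-4-methoxyphenol; 2 3,5-dimethoxyphenylboronic acid
Product: 3 1,3-dibromo-2-(3,5-dimethoxyphenoxy)-5-methoxybenzene (A–B dibromide)
Conditions: Cu(OAc)2 (2 equiv), pyridine (5 equiv), 4 Å MS, CH2Cl2, air, rt
Reagents that add atoms: none
Why: The Chan–Lam–Evans O-arylation runs at room temperature through a copper aryl phenolate, is known to accept 2,6-dihalophenols, and leaves both C–Br bonds intact for step 5, which a thermal Ullmann arylation of 1 would not guarantee.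

Step 2
Reactants: 4 4-bromo-2,6-dimethoxyphenol
Product: 5 5-bromo-1,3-dimethoxy-2-(methoxymethoxy)benzene
Conditions: NaH, MOMCl, DMF, 0 °C to rt
Reagents that add atoms: chloromethyl methyl ether (MOMCl), COCCl
Why: Williamson-type alkylation of the sodium phenolate masks the ring C oxygen as an acetal that is inert to hot carbonate and copper, yet is removed by dilute acid without harm to an aldehyde.

Step 3
Reactants: 5 5-bromo-1,3-dimethoxy-2-(methoxymethoxy)benzene; 6 syringaldehyde (4-hydroxy-3,5-dimethoxybenzaldehyde)
Product: 7 4-[3,5-dimethoxy-4-(methoxymethoxy)phenoxy]-3,5-dimethoxybenzaldehyde (C–D arm as MOM ether)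
Conditions: CuI (20 mol %), 2,2,6,6-tetramethylheptane-3,5-dione (40 mol %), Cs2CO3, NMP, 120 °C, Ar
Reagents that add atoms: none
Why: This is a diketone-accelerated Ullmann diaryl ether synthesis, a variant suited to pairing an electron-poor phenolate with an electron-rich aryl bromide; the bromide of 5 has two free ortho positions, and the non-enolisable aldehyde and the acetal tolerate Cs2CO3.

Step 4
Reactants: 7 C–D arm as MOM ether
Product: 8 4-(4-hydroxy-3,5-dimethoxyphenoxy)-3,5-dimethoxybenzaldehyde (C–D arm phenol)
Conditions: 3 M aq. HCl, THF, 50 °C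
Reagents that add atoms: none
Why: Acid hydrolysis cleaves only the MOM acetal, and in the aqueous medium the aryl methyl ethers, the diaryl ether and the aldehyde are unchanged.

Step 5
Reactants: 3 A–B dibromide; 8 C–D arm phenol (two equivalents react)
Product: 10 1,3-bis[4-(4-formyl-2,6-dimethoxyphenoxy)-2,6-dimethoxyphenoxy]-2-(3,5-dimethoxyphenoxy)-5-methoxybenzene (hexamer dialdehyde), via mono-ether bromide 9 (not isolated)
Conditions: 8 (2.5 equiv), CuI (40 mol %), picolinic acid (80 mol %), K3PO4, DMSO, 110 °C, Ar
Reagents that add atoms: none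
Why: This is a twofold Ullmann coupling under the picolinate conditions known to join 2,6-disubstituted phenols to ortho-substituted aryl halides; the electron-rich phenolate of 8 is a good partner, and its excess carries 9 on to 10.

Step 6
Reactants: 10 hexamer dialdehyde
Product: 12 1,3-bis[4-(4-hydroxy-2,6-dimethoxyphenoxy)-2,6-dimethoxyphenoxy]-2-(3,5-dimethoxyphenoxy)-5-methoxybenzene (hexameric bis-phenol), via hexamer bis-formate 11 (not isolated)
Conditions: mCPBA (2.6 equiv), CH2Cl2, 0 °C to rt; then K2CO3 (cat.), MeOH, Ar, rt
Reagents that add atoms: 3-chloroperoxybenzoic acid (mCPBA), OOC(=O)c1cccc(Cl)c1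
Why: In this Baeyer–Villiger oxidation of an electron-rich benzaldehyde the 4-aryloxy-3,5-dimethoxyphenyl group migrates rather than hydride, as it does for 3,4,5-trimethoxybenzaldehyde, and base-catalysed methanolysis of the aryl formates then frees the two ring D 4-OH groups.

Step 7
Reactants: 12 hexameric bis-phenol; 13 1,3,5-trimethoxybenzene (two equivalents react)
Product: 15 octamer with a 2,4,6-trimethoxyphenyl group on C5 of both rings D and both ring D 4-OH groups free and 17 OMe groups, via mono-arylated heptamer 14 (not isolated)
Conditions: 13 (10 equiv), FeCl3 (20 mol %), t-BuOOt-Bu (2.2 equiv), dry HFIP/CH2Cl2, rt, Ar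
Reagents that add atoms: none
Why: The ring D phenols are the only groups of 12 that can bind FeCl3 as phenolates, so oxidation occurs inside the coordination sphere (tert-butoxyl radicals from the peroxide return the metal to trivalent iron) and gives an electrophilic phenoxyl radical that HFIP stabilises by hydrogen bonding. One of the three equivalent CH carbons of 13 adds to ring D C5, and a further one-electron oxidation with loss of two protons restores both aromatic rings, which leads first to 14 and, after the same events on the other arm, to 15. The closest known reaction is the iron-catalysed dehydrogenative phenol–arene cross-coupling in fluorinated alcohols, which is established for electron-rich, para-oxygenated phenols and for 13 as the arene. No ring is closed and no stereocentre arises, since each new axis carries the symmetric ring E. The step needs attack at an ortho CH only: C1 is fully substituted and shielded by two methoxy groups, C3 and C5 are interchanged by the local mirror plane of ring D so that both give the same product, and bond formation at the radical stage in a dry medium leaves neither a free phenoxenium ion nor water to expel the ring C aryloxide from C1. A large excess of 13 outruns ring A of a second molecule as the nucleophile, while the peroxide is held near one equivalent per arm so that the more crowded biaryl phenol is not arylated again at C3.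

Step 8
Reactants: 15 methylated octamer
Product: 16 CNP0227063.0 (free octameric fucophlorethol with 19 OH groups)
Conditions: BBr3 (3 equiv per OMe), CH2Cl2, −78 °C to rt; ice-water
Reagents that add atoms: none
Why: In this Lewis-acid ether cleavage BBr3 binds each methoxy oxygen and bromide removes the methyl group by SN2, whereas the diaryl ether and biaryl bonds offer no sp3 carbon for attack and should persist.

**Compound list**
1 | 2,6-dibromo-4-methoxyphenol | COc1cc(Br)c(O)c(Br)c1 | starting material
2 | 3,5-dimethoxyphenylboronic acid | COc1cc(OC)cc(B(O)O)c1 | starting material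
3 | 1,3-dibromo-2-(3,5-dimethoxyphenoxy)-5-methoxybenzene | COc1cc(OC)cc(Oc2c(Br)cc(OC)cc2Br)c1 | intermediate
4 | 4-bromo-2,6-dimethoxyphenol | COc1cc(Br)cc(OC)c1O | starting material
5 | 5-bromo-1,3-dimethoxy-2-(methoxymethoxy)benzene | COCOc1c(OC)cc(Br)cc1OC | intermediate
6 | syringaldehyde | COc1cc(C=O)cc(OC)c1O | starting material
7 | 4-[3,5-dimethoxy-4-(methoxymethoxy)phenoxy]-3,5-dimethoxybenzaldehyde | COCOc1c(OC)cc(Oc2c(OC)cc(C=O)cc2OC)cc1OC | intermediate
8 | 4-(4-hydroxy-3,5-dimethoxyphenoxy)-3,5-dimethoxybenzaldehyde | COc1cc(Oc2c(OC)cc(C=O)cc2OC)cc(OC)c1O | intermediate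
9 | mono-ether bromide (one C–D arm on the A–B unit, one C–Br left) | COc1cc(OC)cc(Oc2c(Br)cc(OC)cc2Oc2c(OC)cc(Oc3c(OC)cc(C=O)cc3OC)cc2OC)c1 | intermediate
10 | hexamer dialdehyde | COc1cc(OC)cc(Oc2c(Oc3c(OC)cc(Oc4c(OC)cc(C=O)cc4OC)cc3OC)cc(OC)cc2Oc2c(OC)cc(Oc3c(OC)cc(C=O)cc3OC)cc2OC)c1 | intermediate
11 | hexamer bis-formate | COc1cc(OC)cc(Oc2c(Oc3c(OC)cc(Oc4c(OC)cc(OC=O)cc4OC)cc3OC)cc(OC)cc2Oc2c(OC)cc(Oc3c(OC)cc(OC=O)cc3OC)cc2OC)c1 | intermediate
12 | hexameric bis-phenol (ring D 4-OH free on both arms) | COc1cc(OC)cc(Oc2c(Oc3c(OC)cc(Oc4c(OC)cc(O)cc4OC)cc3OC)cc(OC)cc2Oc2c(OC)cc(Oc3c(OC)cc(O)cc3OC)cc2OC)c1 | intermediate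
13 | 1,3,5-trimethoxybenzene | COc1cc(OC)cc(OC)c1 | starting material
14 | mono-arylated heptamer (ring E on one arm only) | COc1cc(OC)cc(Oc2c(Oc3c(OC)cc(Oc4c(OC)cc(O)c(-c5c(OC)cc(OC)cc5OC)c4OC)cc3OC)cc(OC)cc2Oc2c(OC)cc(Oc3c(OC)cc(O)cc3OC)cc2OC)c1 | intermediate
15 | methylated octamer with both biaryl bonds | COc1cc(OC)cc(Oc2c(Oc3c(OC)cc(Oc4c(OC)cc(O)c(-c5c(OC)cc(OC)cc5OC)c4OC)cc3OC)cc(OC)cc2Oc2c(OC)cc(Oc3c(OC)cc(O)c(-c4c(OC)cc(OC)cc4OC)c3OC)cc2OC)c1 | intermediate
16 | CNP0227063.0 | Oc1cc(O)cc(Oc2c(Oc3c(O)cc(Oc4c(O)cc(O)c(-c5c(O)cc(O)cc5O)c4O)cc3O)cc(O)cc2Oc2c(O)cc(Oc3c(O)cc(O)c(-c4c(O)cc(O)cc4O)c3O)cc2O)c1 | target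

**Step count:** 8 steps in total. The longest linear sequence is 7 steps (steps 2 to 8: 4, 5, 7, 8, 10, 12, 15, 16).

**The three steps most likely to fail**

**Step 7.** Four processes threaten this step:
- Capture at ring D C1, followed by expulsion of the ring C aryloxide and collapse to a quinone.
- Outer-sphere oxidation of the fully etherified rings.
- A second arylation at C3.
- Coupling that stops after one arm.

The fallback sets out from 12 and comes back at 15. It makes the same two C–C bonds by halogenation and cross-coupling instead of by dehydrogenation. The free phenol rings D are the most nucleophilic rings of 12. Amine-mediated ortho-bromination (NBS, 2.0 equiv, cat. i-Pr2NH, CH2Cl2, −78 °C to 0 °C) should therefore give the hexameric bis(5-bromo ring D phenol) F1. A twofold Suzuki–Miyaura coupling with commercial 2,4,6-trimethoxyphenylboronic acid (Pd(OAc)2, SPhos, K3PO4, toluene/H2O, 90 °C) should then give 15. The boronic acid is used in excess to offset protodeboronation.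

**Step 5.** The coupling may stall after the first C–O bond, because the remaining bromide lies in a crowded pocket, and slow turnover may be accompanied by hydrodebromination. The fallback sets out from 3 and comes back at 10. It reverses the polarity of the B–O–C bonds, so that the hub supplies unhindered phenolates and ring C supplies an activated carbon.
- Twofold palladium-catalysed hydroxylation of 3 (Pd2(dba)3, tBuXPhos, KOH, dioxane/H2O, 100 °C) should give 2-(3,5-dimethoxyphenoxy)-5-methoxybenzene-1,3-diol F2.
- Addition–elimination on commercial 4-fluoro-3,5-dimethoxybenzaldehyde (Cs2CO3, DMSO, 120 °C) should give the tetramer dialdehyde F3.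
- Baeyer–Villiger oxidation with mCPBA gives the tetramer bis-formate F4, and catalytic K2CO3 in MeOH gives the tetramer bis-phenol F5.
- A second addition–elimination of F5 on the same fluoroaldehyde installs both rings D and gives 10.

The pairing of fluoroaldehyde substitution with Baeyer–Villiger oxidation is the standard route to 4-aryloxyphenols.

**Step 8.** Ether cleavage may remain incomplete because partly cleaved boron aryloxides fall out of solution, and the free polyphenol may be oxidised by air during purification. The fallback sets out from 15 and comes back at 16. It moves purification and recycling to a protected derivative.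
- After BBr3 treatment and quench, the crude polyphenol is not purified but is exhaustively acetylated (Ac2O, pyridine, cat. DMAP, rt) to the nonadecaacetate F6.
- F6 should be stable and soluble, and separable on silica from congeners that still carry methyl groups. Those congeners are returned to BBr3.
- Transesterification of pure F6 with catalytic HCl in degassed MeOH under argon releases 16 with volatile by-products only.

Further compounds
F1 | step 7 | hexameric bis(5-bromo ring D phenol) | COc1cc(OC)cc(Oc2c(Oc3c(OC)cc(Oc4c(OC)cc(O)c(Br)c4OC)cc3OC)cc(OC)cc2Oc2c(OC)cc(Oc3c(OC)cc(O)c(Br)c3OC)cc2OC)c1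
F2 | step 5 | 2-(3,5-dimethoxyphenoxy)-5-methoxybenzene-1,3-diol | COc1cc(OC)cc(Oc2c(O)cc(OC)cc2O)c1
F3 | step 5 | tetramer dialdehyde, 1,3-bis(4-formyl-2,6-dimethoxyphenoxy)-2-(3,5-dimethoxyphenoxy)-5-methoxybenzene | COc1cc(OC)cc(Oc2c(Oc3c(OC)cc(C=O)cc3OC)cc(OC)cc2Oc2c(OC)cc(C=O)cc2OC)c1
F4 | step 5 | tetramer bis-formate | COc1cc(OC)cc(Oc2c(Oc3c(OC)cc(OC=O)cc3OC)cc(OC)cc2Oc2c(OC)cc(OC=O)cc2OC)c1
F5 | step 5 | tetramer bis-phenol, 1,3-bis(4-hydroxy-2,6-dimethoxyphenoxy)-2-(3,5-dimethoxyphenoxy)-5-methoxybenzene | COc1cc(OC)cc(Oc2c(Oc3c(OC)cc(O)cc3OC)cc(OC)cc2Oc2c(OC)cc(O)cc2OC)c1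
F6 | step 8 | nonadecaacetate of the target | CC(=O)Oc1cc(OC(C)=O)cc(Oc2c(Oc3c(OC(C)=O)cc(Oc4c(OC(C)=O)cc(OC(C)=O)c(-c5c(OC(C)=O)cc(OC(C)=O)cc5OC(C)=O)c4OC(C)=O)cc3OC(C)=O)cc(OC(C)=O)cc2Oc2c(OC(C)=O)cc(Oc3c(OC(C)=O)cc(OC(C)=O)c(-c4c(OC(C)=O)cc(OC(C)=O)cc4OC(C)=O)c3OC(C)=O)cc2OC(C)=O)c1
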